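**Retrosynthetic overview**
1. The target, read as the (2S)-flavanone, is obtained last by removing three MOM ethers from the fully assembled flavanone 16.
2. Ring C of 16 is disconnected at O1–C8a and at C4–C4a, giving ring A as aryne 15 (from silyl triflate 9) and the (S)-beta-silyloxy ester 13, which carries ring B, C2, C3 and C4.
3. Enabling feature: C4a and C8a are adjacent sp2 carbons of ring A, and the C5 oxygen sits next to C4a. They can therefore be the two ends of a 3-alkoxy-aryne that accepts a nucleophile at C8a and leaves a carbanion at C4a. O1 and the C4 carbonyl carbon, separated by C2 and C3, are the matching alkoxide and acyl partners.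
4. 9 comes from phloroglucinol by two carbamate-directed ortho-metalations (TMS, then prenyl). 13 comes from 2-bromoisovanillin by Stille prenylation and an asymmetric Mukaiyama acetate aldol that sets C2.
5. Ring order: rings A and B are bought as arenes; ring C is formed last, in the key step.

Key step: step 10

Assumption: in step 9 the ligand antipode is the one that leads to addition on the Si face of the aldehyde (3S product); the sense is to be confirmed on the first run by chiral HPLC against material from the transfer-hydrogenation fallback.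

**Route**

Step 1
Reactants: 1 benzene-1,3,5-triol (phloroglucinol)
Product: 2 3,5-bis(methoxymethoxy)phenol
Conditions: MOMCl (2.0 equiv), iPr2NEt (2.2 equiv), DMF, 0 °C → rt; chromatography to remove mono- and tris-ethers
Reagents that add atoms: chloromethyl methyl ether, COCCl
Why: Statistical O-alkylation of a threefold-symmetric triol, in which the bis-ether should be the main fraction at this stoichiometry and the one free OH marks the oxygen that later becomes the leaving group.

Step 2
Reactants: 2 3,5-bis(methoxymethoxy)phenol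
Product: 3 3,5-bis(methoxymethoxy)phenyl N,N-diethylcarbamate
Conditions: Et2NCOCl (1.2 equiv), K2CO3, MeCN, 80 °C
Reagents that add atoms: N,N-diethylcarbamoyl chloride, CCN(CC)C(Cl)=O
Why: O-Carbamoylation of the phenoxide installs the strongest ortho-directing group on the unique oxygen.

Step 3
Reactants: 3 3,5-bis(methoxymethoxy)phenyl N,N-diethylcarbamate
Product: 5 3,5-bis(methoxymethoxy)-2-(trimethylsilyl)phenyl N,N-diethylcarbamate, via aryllithium 4 (not isolated)
Conditions: s-BuLi (1.2 equiv), TMEDA, THF, −78 °C; then TMSCl, −78 °C → rt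
Reagents that add atoms: chlorotrimethylsilane, C[Si](C)(C)Cl
Why: Directed ortho-metalation, in which the O-carbamate cooperates with the neighbouring OMOM group so that lithiation should occur at the carbon between them and not between the two OMOM groups, and silylation at −78 °C precedes any anionic ortho-Fries shift.

Step 4
Reactants: 5 3,5-bis(methoxymethoxy)-2-(trimethylsilyl)phenyl N,N-diethylcarbamate
Product: 7 3,5-bis(methoxymethoxy)-2-(3-methylbut-2-en-1-yl)-6-(trimethylsilyl)phenyl N,N-diethylcarbamate, via aryllithium 6 (not isolated)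
Conditions: s-BuLi (1.2 equiv), TMEDA, THF, −78 °C; CuBr·SMe2 (10 mol%), prenyl bromide, −78 → −20 °C
Reagents that add atoms: 1-bromo-3-methylbut-2-ene, CC(C)=CCBr
Why: A second directed ortho-metalation at the remaining carbon between carbamate and OMOM, followed by copper-catalysed SN2 allylation of the aryllithium, should give the linear prenyl group; the silyl group blocks the other ortho position and no benzylic C–H is yet present to compete.

Step 5
Reactants: 7 3,5-bis(methoxymethoxy)-2-(3-methylbut-2-en-1-yl)-6-(trimethylsilyl)phenyl N,N-diethylcarbamate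
Product: 8 3,5-bis(methoxymethoxy)-2-(3-methylbut-2-en-1-yl)-6-(trimethylsilyl)phenol
Conditions: LiAlH4, THF, 0 → 50 °C; aqueous work-up
Reagents that add atoms: none
Why: Reductive cleavage of the aryl O-carbamate, in which hydride attack at the carbonyl expels the hindered phenoxide, while MOM ethers, the aryl–silicon bond and the trisubstituted alkene are inert to LiAlH4.

Step 6
Reactants: 8 3,5-bis(methoxymethoxy)-2-(3-methylbut-2-en-1-yl)-6-(trimethylsilyl)phenol
Product: 9 3,5-bis(methoxymethoxy)-2-(3-methylbut-2-en-1-yl)-6-(trimethylsilyl)phenyl trifluoromethanesulfonate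
Conditions: Tf2O, pyridine, CH2Cl2, −20 → 0 °C
Reagents that add atoms: trifluoromethanesulfonic anhydride, O=S(=O)(OS(=O)(=O)C(F)(F)F)C(F)(F)F
Why: O-Sulfonylation of the phenol completes a 2-(trimethylsilyl)aryl triflate, the standard fluoride-triggered aryne precursor, and the MOM ethers should tolerate the cold, pyridine-buffered conditions.

Step 7
Reactants: 10 2-bromo-3-hydroxy-4-methoxybenzaldehyde
Product: 11 2-bromo-4-methoxy-3-(methoxymethoxy)benzaldehyde
Conditions: MOMCl, iPr2NEt, CH2Cl2, 0 °C → rt
Reagents that add atoms: chloromethyl methyl ether, COCCl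
Why: MOM protection of the phenol, which would otherwise arylate in the key step, using the same group as on ring A so that one final operation removes all three.

Step 8
Reactants: 11 2-bromo-4-methoxy-3-(methoxymethoxy)benzaldehyde
Product: 12 4-methoxy-3-(methoxymethoxy)-2-(3-methylbut-2-en-1-yl)benzaldehyde
Conditions: Pd(PPh3)4 (5 mol%), tributyl(3-methylbut-2-en-1-yl)stannane, DMF, 90 °C
Reagents that add atoms: tributyl(3-methylbut-2-en-1-yl)stannane, CCCC[Sn](CCCC)(CCCC)CC=C(C)C
Why: Stille coupling, in which zerovalent palladium inserts into the C–Br bond activated by the ortho formyl group and reductive elimination at the less substituted allyl terminus should give the linear prenyl arene.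

Step 9
Reactants: 12 4-methoxy-3-(methoxymethoxy)-2-(3-methylbut-2-en-1-yl)benzaldehyde
Product: 13 methyl (3S)-3-[4-methoxy-3-(methoxymethoxy)-2-(3-methylbut-2-en-1-yl)phenyl]-3-[(trimethylsilyl)oxy]propanoate
Conditions: Ti(OiPr)4 (5 mol%), tridentate Schiff-base ligand from 2-amino-2'-hydroxy-1,1'-binaphthyl and 3-bromo-5-tert-butylsalicylaldehyde (5 mol%), 3,5-di-tert-butylsalicylic acid (5 mol%), 1-methoxy-1-(trimethylsilyloxy)ethene, Et2O, −10 °C; non-aqueous work-up, Et3N-deactivated silica
Reagents that add atoms: 1-methoxy-1-(trimethylsilyloxy)ethene, COC(=C)O[Si](C)(C)C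
Why: Catalytic enantioselective Mukaiyama acetate aldol, in which the chiral titanium complex should shield the Re face of the aldehyde so that the ketene acetal adds to the Si face to set the 3S centre, and silyl transfer to the aldolate oxygen in the turnover step delivers the silyl ether directly.

Step 10
Reactants: 13 methyl (3S)-3-[4-methoxy-3-(methoxymethoxy)-2-(3-methylbut-2-en-1-yl)phenyl]-3-[(trimethylsilyl)oxy]propanoate; 9 3,5-bis(methoxymethoxy)-2-(3-methylbut-2-en-1-yl)-6-(trimethylsilyl)phenyl trifluoromethanesulfonate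
Product: 16 (2S)-5,7-bis(methoxymethoxy)-2-[4-methoxy-3-(methoxymethoxy)-2-(3-methylbut-2-en-1-yl)phenyl]-8-(3-methylbut-2-en-1-yl)-2,3-dihydro-4H-chromen-4-one, via potassium alkoxide 14 (not isolated), via aryne 15 (not isolated)
Conditions: 9 (1.2 equiv), KF (1.2 equiv), 18-crown-6 (1.2 equiv), THF, 0 → 23 °C; pH 7 phosphate quench
Reagents that add atoms: none
Why: Proposed new method: fluoride strips the O–SiMe3 group of 13 to give the proton-free alkoxide 14, and fluoride or the methoxide released later triggers 1,2-elimination of 9 to aryne 15; 14 adds through oxygen to the aryne carbon remote from the OMOM-bearing neighbour (future C8a), the aryl anion formed at the carbon ortho to OMOM (future C4a) attacks the methyl ester carbonyl, and methoxide is expelled, so the O–aryl and aryl–acyl bonds form in one cascade. The closest known reaction types are the fluoride-mediated annulation of arynes with salicylate esters to xanthones and the aryne insertion into the C–O bond of carboxylic acids that gives ortho-hydroxyaryl ketones and chromanones; an aliphatic beta-oxy ester as the partner is the untested element. Ring C is the only ring closed, by intermolecular O-arylation followed by a 6-exo-trig, Dieckmann-like acyl substitution by the aryl carbanion. No stereocentre is created, because C2 comes from 13 with its C–O bond untouched and the S configuration is carried over. The step needs three selectivities: regioselective attack on the aryne, secured by the inductive, angle-distorting OMOM group beside one aryne carbon, which also stabilises the ortho carbanion; acyl capture instead of protonation of the aryl anion, secured by the silyl ether as a proton-free alkoxide source; and survival of the base-labile C2 centre, secured by limiting fluoride so that released methoxide is consumed as Me3SiOMe by the remaining silyl groups.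

Step 11
Reactants: 16 (2S)-5,7-bis(methoxymethoxy)-2-[4-methoxy-3-(methoxymethoxy)-2-(3-methylbut-2-en-1-yl)phenyl]-8-(3-methylbut-2-en-1-yl)-2,3-dihydro-4H-chromen-4-one
Product: 17 (2S)-5,7-dihydroxy-2-[3-hydroxy-4-methoxy-2-(3-methylbut-2-en-1-yl)phenyl]-8-(3-methylbut-2-en-1-yl)-2,3-dihydro-4H-chromen-4-one
Conditions: HCl (3 M aq)/MeOH, 45 °C, stopped at full conversion
Reagents that add atoms: none
Why: Acid-catalysed acetal exchange with methanol removes the three MOM groups as dimethoxymethane under conditions mild enough that the ortho-prenyl phenols should not cyclise to chromans and C2, which is not involved, should keep its configuration.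

**Compound list**
1 | benzene-1,3,5-triol (phloroglucinol) | Oc1cc(O)cc(O)c1 | starting material
2 | 3,5-bis(methoxymethoxy)phenol | COCOc1cc(O)cc(OCOC)c1 | intermediate
3 | 3,5-bis(methoxymethoxy)phenyl N,N-diethylcarbamate | CCN(CC)C(=O)Oc1cc(OCOC)cc(OCOC)c1 | intermediate
4 | 2-lithio-3,5-bis(methoxymethoxy)phenyl N,N-diethylcarbamate (formed in the flask) | CCN(CC)C(=O)Oc1cc(OCOC)cc(OCOC)c1[Li] | intermediate
5 | 3,5-bis(methoxymethoxy)-2-(trimethylsilyl)phenyl N,N-diethylcarbamate | CCN(CC)C(=O)Oc1cc(OCOC)cc(OCOC)c1[Si](C)(C)C | intermediate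
6 | 2-lithio-3,5-bis(methoxymethoxy)-6-(trimethylsilyl)phenyl N,N-diethylcarbamate (formed in the flask) | CCN(CC)C(=O)Oc1c([Li])c(OCOC)cc(OCOC)c1[Si](C)(C)C | intermediate
7 | 3,5-bis(methoxymethoxy)-2-(3-methylbut-2-en-1-yl)-6-(trimethylsilyl)phenyl N,N-diethylcarbamate | CCN(CC)C(=O)Oc1c(CC=C(C)C)c(OCOC)cc(OCOC)c1[Si](C)(C)C | intermediate
8 | 3,5-bis(methoxymethoxy)-2-(3-methylbut-2-en-1-yl)-6-(trimethylsilyl)phenol | CC(C)=CCc1c(O)c([Si](C)(C)C)c(OCOC)cc1OCOC | intermediate
9 | 3,5-bis(methoxymethoxy)-2-(3-methylbut-2-en-1-yl)-6-(trimethylsilyl)phenyl trifluoromethanesulfonate | CC(C)=CCc1c(OS(=O)(=O)C(F)(F)F)c([Si](C)(C)C)c(OCOC)cc1OCOC | intermediate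
10 | 2-bromo-3-hydroxy-4-methoxybenzaldehyde | COc1ccc(C=O)c(Br)c1O | starting material
11 | 2-bromo-4-methoxy-3-(methoxymethoxy)benzaldehyde | COCOc1c(OC)ccc(C=O)c1Br | intermediate
12 | 4-methoxy-3-(methoxymethoxy)-2-(3-methylbut-2-en-1-yl)benzaldehyde | COCOc1c(OC)ccc(C=O)c1CC=C(C)C | intermediate
13 | methyl (3S)-3-[4-methoxy-3-(methoxymethoxy)-2-(3-methylbut-2-en-1-yl)phenyl]-3-[(trimethylsilyl)oxy]propanoate | COc1ccc([C@@H](O[Si](C)(C)C)CC(=O)OC)c(CC=C(C)C)c1OCOC | intermediate
14 | potassium (1S)-3-methoxy-1-[4-methoxy-3-(methoxymethoxy)-2-(3-methylbut-2-en-1-yl)phenyl]-3-oxopropan-1-olate (formed in the flask) | COc1ccc([C@@H]([O-])CC(=O)OC)c(CC=C(C)C)c1OCOC.[K+] | intermediate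
15 | 3,5-bis(methoxymethoxy)-6-(3-methylbut-2-en-1-yl)-1,2-didehydrobenzene (aryne, formed in the flask) | CC(C)=CCC1=C(OCOC)C=C(OCOC)C#C1 | intermediate
16 | (2S)-5,7-bis(methoxymethoxy)-2-[4-methoxy-3-(methoxymethoxy)-2-(3-methylbut-2-en-1-yl)phenyl]-8-(3-methylbut-2-en-1-yl)-2,3-dihydro-4H-chromen-4-one | COc1ccc([C@@H]2CC(=O)c3c(OCOC)cc(OCOC)c(CC=C(C)C)c3O2)c(CC=C(C)C)c1OCOC | intermediate
17 | (2S)-5,7-dihydroxy-2-[3-hydroxy-4-methoxy-2-(3-methylbut-2-en-1-yl)phenyl]-8-(3-methylbut-2-en-1-yl)-2,3-dihydro-4H-chromen-4-one | COc1ccc([C@@H]2CC(=O)c3c(O)cc(O)c(CC=C(C)C)c3O2)c(CC=C(C)C)c1O | target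

**Step count**
Total: 11 steps. Longest linear sequence: 8 steps (steps 1–6, 10, 11).

**Steps most likely to fail**

Step 10 (proposed new method). The alkoxide may be lost by retro-aldol cleavage or beta-elimination before it captures the aryne. The aryl anion may be protonated instead of acylated. Released base may open and reclose ring C and erode the configuration at C2. The fallback sets out from 12 and 9 and comes back at 16, using known chemistry in which the stereocentre is no longer carried through the aryne step. Aldehyde 12 is condensed with malonic acid (pyridine, piperidine cat., 90 °C; Knoevenagel–Doebner) to (2E)-3-[4-methoxy-3-(methoxymethoxy)-2-(3-methylbut-2-en-1-yl)phenyl]prop-2-enoic acid F1. F1 and 9 with CsF in THF at 100–125 °C in a sealed tube should undergo the known aryne insertion into the carboxylic acid C–O bond, with acyl migration to carbon, to give (2E)-1-[2-hydroxy-4,6-bis(methoxymethoxy)-3-(3-methylbut-2-en-1-yl)phenyl]-3-[4-methoxy-3-(methoxymethoxy)-2-(3-methylbut-2-en-1-yl)phenyl]prop-2-en-1-one F2. NaOAc in EtOH at reflux closes ring C by oxa-Michael addition to racemic 5,7-bis(methoxymethoxy)-2-[4-methoxy-3-(methoxymethoxy)-2-(3-methylbut-2-en-1-yl)phenyl]-8-(3-methylbut-2-en-1-yl)-2,3-dihydro-4H-chromen-4-one F3. Preparative chromatography on a chiral stationary phase then delivers the 2S enantiomer, which is 16.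

Step 9. Facial selectivity may be poor with an ortho-substituted, electron-rich aldehyde, or the O-silyl group may be lost during isolation. The fallback sets out from 12 and comes back at 13, and sets the stereocentre by ketone reduction instead of aldol addition. Aldehyde 12 is treated with the lithium enolate of methyl acetate (LDA, THF, −78 °C) to give racemic methyl 3-hydroxy-3-[4-methoxy-3-(methoxymethoxy)-2-(3-methylbut-2-en-1-yl)phenyl]propanoate F4. Oxidation with Dess–Martin periodinane (CH2Cl2, rt) gives methyl 3-[4-methoxy-3-(methoxymethoxy)-2-(3-methylbut-2-en-1-yl)phenyl]-3-oxopropanoate F5. Asymmetric transfer hydrogenation with RuCl(p-cymene)[(S,S)-TsDPEN] in HCO2H/Et3N should give, by the usual aryl/alkyl facial model, methyl (3S)-3-hydroxy-3-[4-methoxy-3-(methoxymethoxy)-2-(3-methylbut-2-en-1-yl)phenyl]propanoate F6. TMSCl and imidazole in CH2Cl2 then return to 13.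

Step 4. Metalation may occur between the two OMOM groups instead of next to the carbamate, the carbamoyl group may migrate to carbon (anionic ortho-Fries) before alkylation, or the allylic coupling may transpose. The fallback sets out from 5 and comes back at 8, and delivers the prenyl group by a sigmatropic shift from oxygen instead of by metalation. Carbamate 5 is cleaved with LiAlH4 (THF, 0 → 50 °C) to 3,5-bis(methoxymethoxy)-2-(trimethylsilyl)phenol F7. O-Alkylation with tert-butyl (2-methylbut-3-en-2-yl) carbonate and Pd(PPh3)4 (cat., THF, 0 °C) gives [2-(2-methylbut-3-en-2-yloxy)-4,6-bis(methoxymethoxy)phenyl]trimethylsilane F8. Heating in toluene or N,N-diethylaniline (110–140 °C) should bring about the aromatic Claisen rearrangement to the only free ortho carbon and give 8.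

**Further compounds**
F1 | step 10 | (2E)-3-[4-methoxy-3-(methoxymethoxy)-2-(3-methylbut-2-en-1-yl)phenyl]prop-2-enoic acid | COc1ccc(/C=C/C(O)=O)c(CC=C(C)C)c1OCOC
F2 | step 10 | (2E)-1-[2-hydroxy-4,6-bis(methoxymethoxy)-3-(3-methylbut-2-en-1-yl)phenyl]-3-[4-methoxy-3-(methoxymethoxy)-2-(3-methylbut-2-en-1-yl)phenyl]prop-2-en-1-one | COc1ccc(/C=C/C(=O)c2c(OCOC)cc(OCOC)c(CC=C(C)C)c2O)c(CC=C(C)C)c1OCOC
F3 | step 10 | racemic 5,7-bis(methoxymethoxy)-2-[4-methoxy-3-(methoxymethoxy)-2-(3-methylbut-2-en-1-yl)phenyl]-8-(3-methylbut-2-en-1-yl)-2,3-dihydro-4H-chromen-4-one | COc1ccc(C2CC(=O)c3c(OCOC)cc(OCOC)c(CC=C(C)C)c3O2)c(CC=C(C)C)c1OCOC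
F4 | step 9 | racemic methyl 3-hydroxy-3-[4-methoxy-3-(methoxymethoxy)-2-(3-methylbut-2-en-1-yl)phenyl]propanoate | COc1ccc(C(O)CC(=O)OC)c(CC=C(C)C)c1OCOC
F5 | step 9 | methyl 3-[4-methoxy-3-(methoxymethoxy)-2-(3-methylbut-2-en-1-yl)phenyl]-3-oxopropanoate | COc1ccc(C(=O)CC(=O)OC)c(CC=C(C)C)c1OCOC
F6 | step 9 | methyl (3S)-3-hydroxy-3-[4-methoxy-3-(methoxymethoxy)-2-(3-methylbut-2-en-1-yl)phenyl]propanoate | COc1ccc([C@@H](O)CC(=O)OC)c(CC=C(C)C)c1OCOC
F7 | step 4 | 3,5-bis(methoxymethoxy)-2-(trimethylsilyl)phenol | COCOc1cc(OCOC)c([Si](C)(C)C)c(O)c1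
F8 | step 4 | [2-(2-methylbut-3-en-2-yloxy)-4,6-bis(methoxymethoxy)phenyl]trimethylsilane | COCOc1cc(OCOC)c([Si](C)(C)C)c(OC(C)(C)C=C)c1
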